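## Analysis of the target

Target 16 is a (2S)-flavanone. Ring C is a 2,3-dihydro-4H-pyran-4-one fused through C4a–C8a to the benzene ring A, and the catechol ring B sits on C2. C2 is the only stereocentre; it is benzylic, carries O1 and lies beta to the C4 carbonyl. Enolisation toward C3 under base can therefore expel O1 and open ring C, and acid can ionise the C2–O1 bond; either process racemises the compound. Ring A is fully differentiated: O5 is a free, carbonyl-chelated phenol, O7 a methyl ether, C8 carries the prenyl group and C6 a hydrogen. Routes from phloroglucinol-type arenes must tell three similar oxygens and the C6 and C8 positions apart. The trisubstituted prenyl olefin (protic acid, electrophiles, hydrogenation) and the oxidisable catechol are further sensitive groups. The difficulty is to combine regiocontrol on ring A with control and preservation of C2. The feature used here is that the C4a=C8a bond belongs to rings A and C alike: in ring C alone it is the polarised C5=C6 enol ether bond of a 2-aryl-2,3-dihydropyran-4-one. An enantiopure dihydropyranone can thus carry C2 and serve as the two-carbon partner onto which C5 to C8 are added as one four-carbon unit bearing O5, O7 and the prenyl group.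

## Retrosynthetic reasoning

**16 from 15.** Only the two O–Si bonds on ring B are cut. The catechol is carried as its bis(tert-butyldimethylsilyl) ether because these groups tolerate mild Lewis acids, amine bases and electrophilic bromination, and leave under buffered fluoride. That avoids both the protic acid that threatens the prenyl group and the strong base that opens ring C. The chelated 5-hydroxyl needs no protection.

**15 from 6 and 12.** The bonds C4a–C5 and C8–C8a are cut. These two bonds join the ring A carbons C5 to C8 to the shared C4a=C8a unit, so cutting them leaves ring C and its stereocentre intact in bromopyranone 6. All three ring A substituents then sit on one acyclic piece, diene 12, where their positions are fixed by simple enolate chemistry. Cutting inside ring C instead would leave the stereocentre to be made on a fully substituted arene. The forward reaction has to join the prenyl-bearing diene terminus to the O-bearing carbon of 6 and the ketene acetal carbon to the brominated carbon. It must then aromatise by dehydrobromination and loss of the C5 methoxy group. No stereocentre is created that survives.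

**6 from 5.** The C5–Br bond is cut. Pyranone 5 is nucleophilic at its enol ether carbon, so bromine can be placed there selectively. The bromine raises the dienophilicity of the vinylogous ester and supplies the leaving group needed for aromatisation.

**5 from 2 and 3, and 2 from 1.** The bonds C2–C3 and O1–C6 are cut, which is a hetero-Diels–Alder disconnection. It builds ring C and sets C2 in one catalytic asymmetric operation from aldehyde 2 and diene 3. Aldehyde 2 is the silylated form of 1.

**12 from 11, 11 from 9 through 10, 9 from 7 and 8.** Diene 12 is the silyl dienolate of enol ether 11. Enol ether 11 is the O-methylated form of keto ester 9, reached through ketal 10. Keto ester 9 is cut at the bond between its gamma carbon and the prenyl CH2, which leads back to 7 and 8. This places the prenyl group on the future C8 and the methoxy group on the future C7 before ring A exists.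

## Alternatives that were turned down

**Alternative 1:** Ring A is disconnected at C7–C8, C4a–C8a and C6–C7 into a four-carbon and a two-carbon component. In the forward sense, 3-isopropoxycyclobutenone A2 and the prenyl-bearing siloxyalkyne A3 are heated. Electrocyclic opening to a vinylketene, [2+2] addition of the alkyne, a second ring opening and 6π closure give phenol A1.
- For it: this benzannulation class is established for siloxyalkynes, and its key step stands on firmer ground than that of the chosen route. The alkyne polarity fixes the prenyl group between a free hydroxyl (future O7) and a silyl ether (future O1), with O5 as a third, distinct ether.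
- Against it: A1 is only ring A. C4a is still a C–H flanked by two bulky ethers and must be acylated. Ring C and C2 then have to be made by an enantioselective O1–C2 closure on a 5-oxygenated system, where reversible ring opening erodes enantiopurity. A2 and A3 each need several steps.
- Comparison: the chosen route sets C2 catalytically before ring A exists, delivers ring A already fused and fully substituted in one step, and needs one deprotection afterwards.

**Alternative 2:** The O1–C8a bond is disconnected. The (S)-beta-hydroxy ketone A5 is deprotonated with a strong potassium amide base, and its alkoxide displaces fluoride ortho to the ketone to give flavanone A4.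
- For it: the C2–O bond is never broken, so an aldol-derived configuration is carried through with retention. The fluorine marks C8a, so no 6- versus 8-prenyl ambiguity arises. The closure is intramolecular and mechanistically simple, arguably more predictable than an untested cycloaddition.
- Against it: the potassium aldolate of an aryl beta-hydroxy ketone is set up for retro-aldol cleavage and for dehydration across C2–C3, both of which destroy or racemise C2. The fluorine is flanked by the prenyl group and the acyl group on an electron-rich ring, so substitution should be slow. The pentasubstituted fluoroarene and an asymmetric acetate aldol of a 2,6-disubstituted aryl methyl ketone cost many steps.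
- Comparison: the chosen route builds the ring A carbons from 7 and 8 in three steps and never exposes a beta-oxygenated ketone to strong base.

**Alternative 3:** The C4–C4a bond is disconnected. The (S)-3-aryloxy-3-arylpropanoic acid A7 is activated as a mixed anhydride under strongly acidic conditions and acylates C4a to give the triacetate A6.
- For it: intramolecular Friedel–Crafts closure of 3-aryloxypropanoic acids is a known route to chromanones. C4a is the only free position ortho to O1, and C2 is already in place.
- Against it: the benzylic C2–O1 bond of A7 can ionise or undergo elimination across C2–C3 in the acidic medium. The prenyl olefin can be protonated to a tertiary cation. The 5-acetoxy group deactivates the site of attack. Making A7 requires etherification of a hindered ortho-prenyl phenol at a benzylic carbon with inversion, where elimination competes.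
- Comparison: the chosen route forms no bond at C2 after the catalytic step and keeps strong acid away from the prenyl group, at the price of a key step without direct precedent.

Key step: step 7

Assumption: the titanium complex of (S)-BINOL is taken to direct diene 3 to the Si face of aldehyde 2, which gives (S)-5; if the sense is the opposite, (R)-BINOL is used and nothing else changes.

## Route

Step 1
Reactants: 1 3,4-dihydroxybenzaldehyde
Product: 2 3,4-bis(tert-butyldimethylsilyloxy)benzaldehyde
Conditions: TBSCl (2.3 equiv), imidazole, DMF, rt
Reagents that add atoms: tert-butyldimethylsilyl chloride, CC(C)(C)[Si](C)(C)Cl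
Why: Imidazole-promoted silylation of both phenols; the aldehyde is untouched and the silyl ethers make the aldehyde soluble and compatible with the Lewis acid of step 2.

Step 2
Reactants: 2 3,4-bis(tert-butyldimethylsilyloxy)benzaldehyde; 3 Danishefsky's diene, (E)-1-methoxy-3-(trimethylsilyloxy)buta-1,3-diene
Product: 5 (2S)-2-[3,4-bis(tert-butyldimethylsilyloxy)phenyl]-2,3-dihydro-4H-pyran-4-one, via silyl aldol adduct 4 (not isolated)
Conditions: Ti(OiPr)4 (10 mol%), (S)-BINOL (20 mol%), 4 Å MS, toluene, 0 °C; then CF3CO2H, CH2Cl2, 0 °C
Reagents that add atoms: none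
Why: Catalytic asymmetric hetero-Diels–Alder reaction in its stepwise form: the chiral titanium BINOLate binds the aldehyde and the diene terminus adds to the exposed Si face (Mukaiyama aldol), which sets C2 as S. Acid then closes ring C by oxa-Michael addition and loss of methanol.

Step 3
Reactants: 5 (2S)-2-[3,4-bis(tert-butyldimethylsilyloxy)phenyl]-2,3-dihydro-4H-pyran-4-one
Product: 6 (2S)-5-bromo-2-[3,4-bis(tert-butyldimethylsilyloxy)phenyl]-2,3-dihydro-4H-pyran-4-one
Conditions: NBS (1.05 equiv), CH2Cl2, 0 °C to rt
Reagents that add atoms: N-bromosuccinimide, O=C1CCC(=O)N1Br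
Why: Electrophilic alpha-bromination of a vinylogous ester: C5 is the nucleophilic enol ether carbon and the bromo-oxocarbenium ion loses the C5 proton. The silylated arene is far less nucleophilic and C2 is not involved.

Step 4
Reactants: 7 methyl acetoacetate; 8 prenyl bromide (1-bromo-3-methylbut-2-ene)
Product: 9 methyl 7-methyl-3-oxooct-6-enoate
Conditions: NaH, THF, 0 °C; n-BuLi, 0 °C; 8, 0 °C to rt; aq. HCl
Reagents that add atoms: none
Why: Gamma-alkylation of the acetoacetate dianion: the more basic terminal carbanion attacks the primary allylic bromide in an SN2 reaction.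

Step 5
Reactants: 9 methyl 7-methyl-3-oxooct-6-enoate
Product: 11 methyl (2E)-3-methoxy-7-methylocta-2,6-dienoate, via dimethyl ketal 10 (not isolated)
Conditions: HC(OMe)3, MeOH, H2SO4 (cat.), rt; then TsOH (cat.), toluene, 90 °C, removal of MeOH
Reagents that add atoms: trimethyl orthoformate, COC(OC)OC; methanol, CO
Why: Acid-catalysed ketalisation with the orthoformate as water scavenger, then elimination of methanol to the conjugated (E)-enol ether. Catalytic acid without a nucleophile leaves the trisubstituted olefin alone, as in routine acetalisations of prenylated carbonyl compounds.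

Step 6
Reactants: 11 methyl (2E)-3-methoxy-7-methylocta-2,6-dienoate
Product: 12 (3Z)-1,3-dimethoxy-7-methyl-1-(trimethylsilyloxy)octa-1,3,6-triene
Conditions: LiN(iPr)2, THF, −78 °C; TMSCl, −78 °C to rt; pentane, filtration, used crude
Reagents that add atoms: chlorotrimethylsilane, C[Si](C)(C)Cl
Why: Kinetic gamma-deprotonation of the beta-methoxy enoate and O-silylation of the dienolate, the standard entry to 1,3-dimethoxy-1-silyloxydienes. The geometry at C3=C4 has no lasting consequence because that carbon becomes the aromatic C8.

Step 7
Reactants: 6 (2S)-5-bromo-2-[3,4-bis(tert-butyldimethylsilyloxy)phenyl]-2,3-dihydro-4H-pyran-4-one; 12 (3Z)-1,3-dimethoxy-7-methyl-1-(trimethylsilyloxy)octa-1,3,6-triene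
Product: 15 (2S)-2-[3,4-bis(tert-butyldimethylsilyloxy)phenyl]-5-hydroxy-7-methoxy-8-(3-methylbut-2-enyl)chroman-4-one, via bromo ketal cycloadduct 13 (not isolated), via bromo dione 14 (not isolated)
Conditions: 12 (3 equiv), Eu(fod)3 (10 mol%; fod = 6,6,7,7,8,8,8-heptafluoro-2,2-dimethyloctane-3,5-dionate), toluene, 0 to 50 °C; then 0.5 M HCl, THF, 0 °C; then Et3N, CH2Cl2, 0 °C to rt
Reagents that add atoms: none
Why: Proposed new method: the closest known reaction type is the Diels–Alder reaction and aromatisation of 1,3-dioxygenated 1-silyloxydienes with halogenated quinones and alpha-halo enones, transferred here to an alpha-bromo vinylogous ester. The europium chelate activates the C4 carbonyl of 6, and diene 12 adds either in a concerted, strongly asynchronous [4+2] reaction or by Mukaiyama–Michael attack followed by collapse of the zwitterion. In both cases the prenyl-bearing terminus bonds to the O-bearing beta carbon (future C8a) and the ketene acetal carbon to the brominated alpha carbon (future C4a), so ring A is closed by intermolecular [4+2] annulation onto the C5=C6 bond of the pyranone. The required regiochemistry (prenyl next to O1, acetal oxygen next to C4) follows from pairing the most nucleophilic diene carbon with the enone beta position, and the bromine lowers the acceptor orbital of the otherwise sluggish push-pull enone. Dilute acid cleaves the mixed silyl methyl ketal of 13 at Si–O to the vinylogous ester 14. Triethylamine then enolises 14 toward C8 and removes HBr across C4a–C8a; H and Br are cis in the first-formed adduct, but the elimination is driven by aromatisation, and reversible opening of the O1–C8a bond in the dienolate offers an anti pathway. The centres formed at C4a, C5, C8 and C8a are all destroyed, so no new stereocentre has to be controlled. C2 lies outside the reacting system and keeps its S configuration because the base is too weak to open ring C at O1–C2.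

Step 8
Reactants: 15 (2S)-2-[3,4-bis(tert-butyldimethylsilyloxy)phenyl]-5-hydroxy-7-methoxy-8-(3-methylbut-2-enyl)chroman-4-one
Product: 16 (2S)-2-(3,4-dihydroxyphenyl)-5-hydroxy-7-methoxy-8-(3-methylbut-2-enyl)chroman-4-one
Conditions: Bu4NF, AcOH (1:1), THF, 0 °C, under argon
Reagents that add atoms: none
Why: Fluoride-mediated cleavage of the two aryl silyl ethers. The acetic acid buffer protonates the phenoxides at once and keeps the medium below the basicity at which ring C opens by E1cB at O1–C2, so C2 should not racemise; the prenyl group and the methyl ether are inert.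

## Compound list

1 | 3,4-dihydroxybenzaldehyde | O=Cc1ccc(O)c(O)c1 | starting material
2 | 3,4-bis(tert-butyldimethylsilyloxy)benzaldehyde | O=Cc1ccc(O[Si](C)(C)C(C)(C)C)c(O[Si](C)(C)C(C)(C)C)c1 | intermediate
3 | Danishefsky's diene, (E)-1-methoxy-3-(trimethylsilyloxy)buta-1,3-diene | CO/C=C/C(=C)O[Si](C)(C)C | starting material
4 | (1E,5S)-5-[3,4-bis(tert-butyldimethylsilyloxy)phenyl]-1-methoxy-5-(trimethylsilyloxy)pent-1-en-3-one | CO/C=C/C(=O)C[C@H](O[Si](C)(C)C)c1ccc(O[Si](C)(C)C(C)(C)C)c(O[Si](C)(C)C(C)(C)C)c1 | intermediate (not isolated)
5 | (2S)-2-[3,4-bis(tert-butyldimethylsilyloxy)phenyl]-2,3-dihydro-4H-pyran-4-one | O=C1C[C@@H](c2ccc(O[Si](C)(C)C(C)(C)C)c(O[Si](C)(C)C(C)(C)C)c2)OC=C1 | intermediate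
6 | (2S)-5-bromo-2-[3,4-bis(tert-butyldimethylsilyloxy)phenyl]-2,3-dihydro-4H-pyran-4-one | O=C1C[C@@H](c2ccc(O[Si](C)(C)C(C)(C)C)c(O[Si](C)(C)C(C)(C)C)c2)OC=C1Br | intermediate
7 | methyl acetoacetate | CC(=O)CC(=O)OC | starting material
8 | prenyl bromide, 1-bromo-3-methylbut-2-ene | CC(C)=CCBr | starting material
9 | methyl 7-methyl-3-oxooct-6-enoate | COC(=O)CC(=O)CCC=C(C)C | intermediate
10 | methyl 3,3-dimethoxy-7-methyloct-6-enoate | COC(=O)CC(OC)(OC)CCC=C(C)C | intermediate (not isolated)
11 | methyl (2E)-3-methoxy-7-methylocta-2,6-dienoate | COC(=O)/C=C(/OC)CCC=C(C)C | intermediate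
12 | (3Z)-1,3-dimethoxy-7-methyl-1-(trimethylsilyloxy)octa-1,3,6-triene (C1=C2 geometry not defined) | COC(O[Si](C)(C)C)=C/C(OC)=C/CC=C(C)C | intermediate
13 | (2S)-4a-bromo-2-[3,4-bis(tert-butyldimethylsilyloxy)phenyl]-5,7-dimethoxy-8-(3-methylbut-2-enyl)-5-(trimethylsilyloxy)-2,3,4a,5,8,8a-hexahydro-4H-chromen-4-one (transient centres C4a, C5, C8, C8a not defined) | O=C1C[C@@H](c2ccc(O[Si](C)(C)C(C)(C)C)c(O[Si](C)(C)C(C)(C)C)c2)OC2C(CC=C(C)C)C(OC)=CC(OC)(O[Si](C)(C)C)C12Br | intermediate (not isolated)
14 | (2S)-4a-bromo-2-[3,4-bis(tert-butyldimethylsilyloxy)phenyl]-7-methoxy-8-(3-methylbut-2-enyl)-2,3,8,8a-tetrahydro-4H-chromene-4,5(4aH)-dione (transient centres C4a, C8, C8a not defined) | O=C1C[C@@H](c2ccc(O[Si](C)(C)C(C)(C)C)c(O[Si](C)(C)C(C)(C)C)c2)OC2C(CC=C(C)C)C(OC)=CC(=O)C12Br | intermediate (not isolated)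
15 | (2S)-2-[3,4-bis(tert-butyldimethylsilyloxy)phenyl]-5-hydroxy-7-methoxy-8-(3-methylbut-2-enyl)chroman-4-one | COc1cc(O)c2c(c1CC=C(C)C)O[C@H](c1ccc(O[Si](C)(C)C(C)(C)C)c(O[Si](C)(C)C(C)(C)C)c1)CC2=O | intermediate
16 | (2S)-2-(3,4-dihydroxyphenyl)-5-hydroxy-7-methoxy-8-(3-methylbut-2-enyl)chroman-4-one | COc1cc(O)c2c(c1CC=C(C)C)O[C@H](c1ccc(O)c(O)c1)CC2=O | target

## Step count and least certain steps

Total step count: 8. Longest linear sequence: 5 steps (steps 1, 2, 3, 7, 8; the diene branch, steps 4, 5, 6, 7, 8, is equally long).

**Step 7 (key step, new method).** Four processes may defeat it: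
- The cycloaddition may be slower than decomposition of the diene, because the dienophile is a vinylogous ester.
- The reaction may stop after the first C–C bond, because the second bond joins two fully substituted carbons.
- Dehydrobromination may be sluggish, since the C8a hydrogen is not acidified by a carbonyl and starts cis to bromine; halophilic loss of bromine or opening at O1–C8a would then compete.
- Prolonged exposure to base may erode the configuration at C2.

The fallback uses known chemistry, sets out from prenyl bromide 8 and returns at 15. Ring A is taken from a preformed arene and C2 is set by conjugate arylation.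
- Commercial 1-(2,6-dihydroxy-4-methoxyphenyl)ethanone is mono-O-alkylated with 8 (K2CO3, acetone) to 1-[2-hydroxy-4-methoxy-6-(3-methylbut-2-enyloxy)phenyl]ethanone F1; the second, chelated hydroxyl is much less reactive.
- Heating F1 with N,N-dimethylformamide dimethyl acetal gives the enaminone F2, which closes on silica gel to 7-methoxy-5-(3-methylbut-2-enyloxy)chromone F3.
- Separately, commercial 4-bromobenzene-1,2-diol is silylated (TBSCl, imidazole) to 4-bromo-1,2-bis(tert-butyldimethylsilyloxy)benzene F4. Bromine–lithium exchange (n-BuLi, −78 °C), B(OiPr)3 and aqueous work-up give the boronic acid F5.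
- Rhodium-catalysed asymmetric 1,4-addition of F5 to F3 ([Rh(OH)(cod)]2 with a chiral MeO-BIPHEP-type bisphosphine, antipode chosen for 2S, toluene/water) gives the 5-prenyloxy flavanone F6.
- The europium-catalysed Claisen–Cope rearrangement of F6 (Eu(fod)3, CHCl3, 60 °C) moves the prenyl group from O5 through C6 to C8 and gives 15.

**Step 2.** Turnover may be slow and facial selectivity modest with this electron-rich aldehyde, because a non-selective background aldol pathway can compete with the chiral titanium complex. The fallback sets out from 2 and returns at 5. It replaces Lewis acid catalysis and diene 3 by hydrogen-bond catalysis and a more reactive aminodiene. Aldehyde 2 and 1-(dimethylamino)-3-(tert-butyldimethylsilyloxy)buta-1,3-diene react in toluene at −40 °C with a tetra(1-naphthyl) TADDOL (antipode chosen for Si-face attack) to give the aminal cycloadduct F7. Acetyl chloride at −78 °C converts F7 into 5.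

**Step 6.** The diene may be lost through incomplete gamma-deprotonation, C-silylation or hydrolysis during isolation; the acid used in step 5 is a lesser risk for the prenyl olefin. The fallback sets out from 9 and returns at 15. It changes the diene type and moves the O7 methylation to the end.
- Keto ester 9 is silylated (TMSCl, Et3N) to the enol ether F8.
- Deprotonation and silylation (LiN(iPr)2, TMSCl, −78 °C) give the bis(silyloxy)diene F9.
- Under the conditions of step 7, F9 and 6 give the cycloadduct F10, which is aromatised in the same way to the 5,7-dihydroxyflavanone F11.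
- The acidic, non-chelated 7-hydroxyl of F11 is methylated selectively (Me3SiCHN2, MeOH/toluene, 0 °C) to give 15.

## Further compounds

F1 | step 7 | 1-[2-hydroxy-4-methoxy-6-(3-methylbut-2-enyloxy)phenyl]ethanone | COc1cc(O)c(C(C)=O)c(OCC=C(C)C)c1
F2 | step 7 | (2E)-3-(dimethylamino)-1-[2-hydroxy-4-methoxy-6-(3-methylbut-2-enyloxy)phenyl]prop-2-en-1-one | COc1cc(O)c(C(=O)/C=C/N(C)C)c(OCC=C(C)C)c1
F3 | step 7 | 7-methoxy-5-(3-methylbut-2-enyloxy)-4H-chromen-4-one | COc1cc(OCC=C(C)C)c2c(=O)ccoc2c1
F4 | step 7 | 4-bromo-1,2-bis(tert-butyldimethylsilyloxy)benzene | Brc1ccc(O[Si](C)(C)C(C)(C)C)c(O[Si](C)(C)C(C)(C)C)c1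
F5 | step 7 | [3,4-bis(tert-butyldimethylsilyloxy)phenyl]boronic acid | OB(O)c1ccc(O[Si](C)(C)C(C)(C)C)c(O[Si](C)(C)C(C)(C)C)c1
F6 | step 7 | (2S)-2-[3,4-bis(tert-butyldimethylsilyloxy)phenyl]-7-methoxy-5-(3-methylbut-2-enyloxy)chroman-4-one | COc1cc(OCC=C(C)C)c2c(c1)O[C@H](c1ccc(O[Si](C)(C)C(C)(C)C)c(O[Si](C)(C)C(C)(C)C)c1)CC2=O
F7 | step 2 | (6S)-6-[3,4-bis(tert-butyldimethylsilyloxy)phenyl]-4-(tert-butyldimethylsilyloxy)-N,N-dimethyl-5,6-dihydro-2H-pyran-2-amine (C2 of the pyran not defined) | CN(C)C1C=C(O[Si](C)(C)C(C)(C)C)C[C@@H](c2ccc(O[Si](C)(C)C(C)(C)C)c(O[Si](C)(C)C(C)(C)C)c2)O1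
F8 | step 6 | methyl 7-methyl-3-(trimethylsilyloxy)octa-2,6-dienoate | COC(=O)C=C(O[Si](C)(C)C)CCC=C(C)C
F9 | step 6 | 1-methoxy-7-methyl-1,3-bis(trimethylsilyloxy)octa-1,3,6-triene | COC(O[Si](C)(C)C)=CC(O[Si](C)(C)C)=CCC=C(C)C
F10 | step 6 | (2S)-4a-bromo-2-[3,4-bis(tert-butyldimethylsilyloxy)phenyl]-5-methoxy-8-(3-methylbut-2-enyl)-5,7-bis(trimethylsilyloxy)-2,3,4a,5,8,8a-hexahydro-4H-chromen-4-one (transient centres not defined) | O=C1C[C@@H](c2ccc(O[Si](C)(C)C(C)(C)C)c(O[Si](C)(C)C(C)(C)C)c2)OC2C(CC=C(C)C)C(O[Si](C)(C)C)=CC(OC)(O[Si](C)(C)C)C12Br
F11 | step 6 | (2S)-2-[3,4-bis(tert-butyldimethylsilyloxy)phenyl]-5,7-dihydroxy-8-(3-methylbut-2-enyl)chroman-4-one | Oc1cc(O)c2c(c1CC=C(C)C)O[C@H](c1ccc(O[Si](C)(C)C(C)(C)C)c(O[Si](C)(C)C(C)(C)C)c1)CC2=O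
A1 | alternative 1 | 5-isopropoxy-2-(3-methylbut-2-enyl)-3-(triisopropylsilyloxy)phenol | Oc1cc(OC(C)C)cc(O[Si](C(C)C)(C(C)C)C(C)C)c1CC=C(C)C
A2 | alternative 1 | 3-isopropoxycyclobut-2-en-1-one | CC(C)OC1=CC(=O)C1
A3 | alternative 1 | triisopropyl[(5-methylhex-4-en-1-yn-1-yl)oxy]silane | CC(C)=CCC#CO[Si](C(C)C)(C(C)C)C(C)C
A4 | alternative 2 | (2S)-7-methoxy-2-[3,4-bis(methoxymethoxy)phenyl]-8-(3-methylbut-2-enyl)-5-(triisopropylsilyloxy)chroman-4-one | COc1cc(O[Si](C(C)C)(C(C)C)C(C)C)c2c(c1CC=C(C)C)O[C@H](c1ccc(OCOC)c(OCOC)c1)CC2=O
A5 | alternative 2 | (3S)-1-[2-fluoro-4-methoxy-3-(3-methylbut-2-enyl)-6-(triisopropylsilyloxy)phenyl]-3-hydroxy-3-[3,4-bis(methoxymethoxy)phenyl]propan-1-one | COc1cc(O[Si](C(C)C)(C(C)C)C(C)C)c(C(=O)C[C@H](O)c2ccc(OCOC)c(OCOC)c2)c(F)c1CC=C(C)C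
A6 | alternative 3 | (2S)-5-acetoxy-2-(3,4-diacetoxyphenyl)-7-methoxy-8-(3-methylbut-2-enyl)chroman-4-one | COc1cc(OC(C)=O)c2c(c1CC=C(C)C)O[C@H](c1ccc(OC(C)=O)c(OC(C)=O)c1)CC2=O
A7 | alternative 3 | (3S)-3-[5-acetoxy-3-methoxy-2-(3-methylbut-2-enyl)phenoxy]-3-(3,4-diacetoxyphenyl)propanoic acid | COc1cc(OC(C)=O)cc(O[C@H](c2ccc(OC(C)=O)c(OC(C)=O)c2)CC(=O)O)c1CC=C(C)C
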